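The ratio of the two catalyst charges, 5.13, is our floor for the second question: it is the factor if rate follows the catalyst charged and none is lost.

common to all: starting material 0.015 M

| flask | partner | free catalyst | remark |
|---|---|---|---|
| epsilon | 0.0142 M | 0.55 mM | run made earlier |
| eta | 0.0142 M | 0.86 mM | run made earlier |
| zeta | 0.0071 M | 0.39 mM | run made earlier |
| flask | 0.0142 M | 0.39 mM |  |

| run | time / min | target / % | starting material / % |
|---|---|---|---|
| epsilon | 6.00 | 19.4 | 82.3 |
| epsilon | 12.0 | 30.2 | 68.7 |
| epsilon | 25.0 | 52.5 | 47.6 |
| epsilon | 40.0 | 66.5 | 34.1 |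
| epsilon | 80.0 | 82.3 | 18.0 |
| eta | 15.0 | 51.4 | 48.8 |
| eta | 30.0 | 74.3 | 26.5 |
| eta | 50.0 | 86.4 | 14.3 |
| eta | 60.0 | 88.9 | 11.6 |
| eta | 80.0 | 91.3 | 8.7 |
| zeta | 8.00 | 14.5 | 86.4 |
| zeta | 20.0 | 26.0 | 72.6 |
| zeta | 40.0 | 36.5 | 63.8 |
| zeta | 60.0 | 41.7 | 57.0 |
| zeta | 80.0 | 42.7 | 58.3 |

(standard deviation of a reading: 1 percentage point)

* factor on the rate of making target when 30% of the starting material are converted if partner is charged twice over
* factor on the rate when 30% of the starting material are converted if free catalyst is charged at 2.0 mM instead

- the earlier runs were read with a standard deviation of 1 percentage point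

For the ceiling we compare two runs at nearly one composition. Epsilon has 47.6% of its starting material left after 25.0 min, and eta has 48.8% left after 15.0 min. Charge times time, epsilon over eta, is

  1.07

So the quicker run needed less catalyst-time. We read this as wear. If mean catalyst age is half the elapsed time, the wear rate, the fraction of working catalyst lost per minute, is

  0.0128 min⁻¹

This is a rough reading: the two runs differ by 1.2 points in what is left, and each reading carries a scatter of 1 point.

Epsilon's catalyst-time at 12.0 min, where 68.7% is left, puts 30% conversion in the flask at 16.9 min and at 2.0 mM at 3.30 min. With no loss at 2.0 mM the ceiling is 6.37. Letting that flask age too tightens it to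

    6.10

For doubled partner, the partner left at 30% conversion bounds the factor between 1 and 2.46.

The forecast gives 1.4 and 5.9, the latter because speed “preserves more active catalyst”; that sits below our 6.10.

The simulation gives 1.26 and 5.73, inside both brackets.

    partner + free catalyst → catalyst intermediate A (k = 346 M⁻¹ min⁻¹)
    starting material + catalyst intermediate A → catalyst intermediate B (k = 79.8 M⁻¹ min⁻¹)
    catalyst intermediate B → free catalyst + target (k = 75.9 min⁻¹)
    free catalyst → spent catalyst (k = 0.0546 min⁻¹)

The flask reaches 30% conversion at 16.1 min. Our wear rate leaves 81.4% of the catalyst unspent by then, and the flask has 16.5% as spent catalyst. Carried to the 2.0 mM flask, the wear rate favours it by 1.19. The simulated comparison is catalyst intermediate A at equal conversion, 73.6% of the catalyst there against 66.0% in the flask, a ratio of 1.12, which multiplied by 5.13 is 5.72.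

The runs stem from a simulated flask with constants of no real substance; noise was put on by code.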